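## The problem

Compound 34 is a briarane. A ten-membered carbocycle (C1–C10) shares its C1–C10 edge with a cyclohexene (C1, C10–C14) and its C7–C8 edge with a γ-lactone (C7, C8, C17, C19, O). C2 and C9 are trans on the six-membered ring, and C6 and C9 are trans on the lactone.

Nine stereocentres must be set. Four are contiguous on the cyclohexene (quaternary C1, C10, C11, C12). Two are the flanking carbinols C2 and C9. Three form the lactone triad C7/C8/C17, in which C8 is a fully substituted carbinol.

The ring centres can steer their neighbours: C1 can control C2 and C10 can control C9 through Felkin–Anh additions, and C9 can then control C7/C8 as an allylic stereocentre. C17 is epimerisable and can be left to equilibration.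

The C5=C6 alkene is tetrasubstituted, carries chlorine and must hold C4 and C7 on the same side. Its geometry therefore has to be fixed before the ring exists, not by olefination or metathesis.

Several groups are fragile:
- the two allylic acetates (base, hydride, zerovalent palladium);
- the β-hydroxy lactone (retro-aldol, E1cB loss of the C8 oxygen);
- the allylic C7–O bond.

Closure of the ten-membered ring is costly in entropy and transannular strain.

One feature opens the problem. C8 bears oxygen and is bonded to both C7 and C17, while C19 reaches C7 through a single oxygen atom. Removing that oxygen leaves C7–C8–C17–C19 as a 3-oxycyclobutanone, the adduct of a ketene with a C7=C8 enol ether. One stereospecific cycloaddition can thus deliver both lactone C–C bonds and the C7/C8 pair.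

## Retrosynthesis

**C4–C5 (34 ⇒ 33 ⇒ 31).** After removal of the two silyl ethers of 33, the macrocycle is opened between sp3 C4 and sp2 C5.
- A cut at C2–C3 or C9–C10 would sacrifice a stereocentre. A cut at C5=C6 would sacrifice the alkene geometry.
- The seco compound 31 keeps every stereocentre and carries a terminal vinyl group and a C5 enol triflate.
- The forward step is a hydroboration followed by an intramolecular B-alkyl Suzuki coupling. It must tolerate two acetates and a lactone.

**C19–O–C7 and C17–H (31 ⇒ 30 ⇒ 29).** The C17 hydrogen is exchanged for chlorine, and the ring oxygen is taken out between C19 and C7.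
- The chlorine makes the ketene reactive and suppresses migration of C17, so the Baeyer–Villiger step can only move C7, with retention.
- Dechlorinating first would leave two secondary carbons competing for migration.
- The forward steps need a peracid that spares three alkenes and a reduction that does not expel the C8 oxygen.

**C7–C19 and C8–C17 (29 ⇒ 26 + 28).**
- An aldol of a propionate on a C8 ketone would form only one of these bonds and would leave C7 oxygenation to a separate event.
- The [2+2] cut forms both bonds and links C7 to C8 through the alkene geometry.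
- The precursor 26 is acyclic between C5 and C9. There a Z enol ether is easy to secure, which would not hold inside a ten-membered ring.
- The forward reaction needs regiocontrol (polarity), retention of the alkene geometry, and face selection by C9.

**O–Si, C8=O and C9–H (26 ⇒ 25 ⇒ 24 ⇒ 23).**
- Both silyl groups of 26 come from one soft enolisation and silylation of acyloin 25. This saves a separate C9 protecting group.
- A Felkin–Anh analysis at C10 shows that adding a C8 nucleophile to a C9 aldehyde would give the wrong C9 epimer. Delivering hydride to a C9 ketone gives the right one.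
- C9 is therefore traced to ketone 23, with C8 masked as a dithiane.

**C7–C8 and the acetates (23 ⇒ 20 ⇒ 18 + 4).**
- The acetates of 23 are installed only after the last strongly basic step.
- Lithiating a dithiane that already carries the halogenated butenyl chain would destroy the cross-coupling handle. The order is therefore reversed.
- The acidic C8–H of 2-acyl dithiane 18 is removed with NaH, and the stabilised anion is alkylated with allylic bromide 4.
- This splits the molecule into a C5–C7 piece and the complete cyclohexene piece.

**C8–C9 (18 ⇒ 15 + 16).**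
- C8 is supplied by 1,3-dithiane 16.
- The acyl donor is the bridged lactone 15, not a hindered ethyl ester. The lactone ties the carbonyl back, releases the C12 hydroxyl on opening and needs no protecting group.

**C12–H, C11–H (15 ⇒ 13 ⇒ 11).**
- All reagents should reach C11 and C12 from the α face, because C15, C9 and C20 crowd the β face.
- Hydrogen is therefore what is delivered: a proton to C11 and hydride to C12.
- The resulting 12β-oxygen is used first, for lactone 15, and inverted later by acetate, again from the α face.

**C2–C3, then C1–C14 and C10–C11 (11 ⇒ 9 ⇒ 8 ⇒ 6 + 7).**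
- The vinyl group is removed from C2, leaving an aldehyde on quaternary C1.
- The ring is then split into siloxydiene 6 and the commercial trans-enal ester 7.
- This Diels–Alder cut creates C1 and C10 with the correct trans C2/C9 relationship in one step from two five-carbon units.
- Alkylation routes to the quaternary centre would need many more steps.

**C5–O (4 ⇒ 2 ⇒ 1).**
- Electrophilic iodochlorination of a but-2-ynoate would place chlorine on C5 and iodine on C6.
- The handle is therefore an enol triflate of commercial 1, whose geometry is set by a lithium chelate.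

## Roads not taken

**Alternative 1:** The cut removes C6–Cl and C7–O together and leads to the ten-membered 5,6-allene hydroxy acid A1. In the forward direction N-chlorosuccinimide would deliver Cl+ to the central allene carbon C6, and the C19 carboxyl group would add anti at C7. The product is A2, the C9 triethylsilyl ether of 34.
- *Merits:* lactone and chloroalkene appear together in the penultimate step. No C17 chlorine has to be carried and erased. The alkene geometry follows from the allene axis.
- *Weak points:* the C8 carbinol with its C17 side chain must already be in place, so the hardest centre is not addressed by the key step. A medium-ring allene of defined axial chirality has to be closed and kept configurationally intact. Cl+ can also attack the C5=C6 π-bond face leading to the other alkene isomer, the C8 hydroxyl can compete as nucleophile, and C13=C14 is exposed to the halogenating agent.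
- *Comparison:* this road is shorter after ring closure and better in endgame economy. The chosen plan offers instead a stereospecific link between C7 and C8 and an alkene geometry that is settled in step 1 and never at risk.

**Alternative 2:** Reconnecting C3 with C8 hides the ten-membered ring in the trans-fused tricyclic chlorocyclohexadiene A3. Irradiation would open ring A conrotatorily, cleaving C3–C8 to give triene A4 with a ring-cis C5=C6 bond.
- *Merits:* the medium ring arises by ring expansion without an entropic penalty, which is exactly where the chosen plan is weakest. The C5=C6 geometry is inherited from a six-membered ring.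
- *Weak points:*
  - Cyclohexadiene and triene form photostationary mixtures with re-closure, E/Z isomerisation and sigmatropic hydrogen shifts.
  - The C–Cl bond of a chlorodiene is itself photolabile.
  - Two E alkenes in a ten-membered ring are strained.
  - A4 still lacks the C7 and C8 oxygens. C7=C8 would have to be oxidised on one face, and C3=C4 reduced, in the presence of three other alkenes.
  - The C8 quaternary centre built into A3 is destroyed.
- *Comparison:* this road is better for ring formation but worse for everything that follows. The chosen plan accepts a risky macrocyclisation in exchange for having all oxygen functions and stereocentres in place beforehand.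

**Alternative 3:** The cut is C1–C10. The silyl ketene acetal of δ-lactone A5 would rearrange through an enforced boat (Ireland–Claisen), breaking C13–O and giving cyclohexene acid A6 with C13=C14 in place.
- *Merits:* chirality transfer is reliable. C11 and C12 come from acyclic aldol chemistry with the correct configuration, so neither the C11 re-protonation nor the C12 inversion of the chosen route would be needed. In this respect it is superior.
- *Weak points:* it solves only the cyclohexene. The lactone, C8, the chloroalkene and the macrocycle remain open. A5 needs three stereocentres and a Z trisubstituted alkene from a long linear sequence. C2 arrives as a benzyloxymethyl group that still requires deprotection, oxidation and vinyl addition.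
- *Comparison:* as a fragment synthesis it could replace steps 4–10. As the strategic step it leaves the central problem untouched. The Diels–Alder entry reaches the same ring in far fewer operations.

Key step: step 19

Convention: atom numbers are briarane numbers throughout. β is the face of the cyclohexene that carries the C15 methyl group, and α is the opposite face.

Assumption: the (R)-diphenylprolinol-derived cationic oxazaborolidine is taken to expose the face of 7 that leads to (1S,10S)-8. If the sense is opposite, the equally available (S)-catalyst is used and nothing else changes.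

## Steps

Step 1
Reactants: 1 methyl 2-chloro-3-oxobutanoate
Product: 2 methyl (E)-2-chloro-3-(trifluoromethylsulfonyloxy)but-2-enoate
Conditions: Tf2O, Et3N, LiOTf, CH2Cl2, 0 °C
Reagents that add atoms: trifluoromethanesulfonic anhydride, O=S(=O)(OS(=O)(=O)C(F)(F)F)C(F)(F)F
Why: Stereoselective enol triflate formation from a lithium-chelated β-keto ester enolate; the chelate holds the enolate oxygen cis to the ester carbon C7, so OTf ends cis to C7 and trans to Cl, which is the ring-cis C5=C6 geometry.

Step 2
Reactants: 2 methyl (E)-2-chloro-3-(trifluoromethylsulfonyloxy)but-2-enoate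
Product: 3 (E)-3-chloro-4-hydroxybut-2-en-2-yl trifluoromethanesulfonate
Conditions: i-Bu2AlH (2.2 equiv), CH2Cl2, −78 °C; Rochelle salt
Reagents that add atoms: none
Why: 1,2-Reduction of an enoate to the allylic alcohol; vinyl triflates and vinyl chlorides are not touched by i-Bu2AlH at low temperature and the alkene geometry cannot change.

Step 3
Reactants: 3 (E)-3-chloro-4-hydroxybut-2-en-2-yl trifluoromethanesulfonate
Product: 4 (E)-4-bromo-3-chlorobut-2-en-2-yl trifluoromethanesulfonate
Conditions: CBr4, PPh3, CH2Cl2, 0 °C
Reagents that add atoms: carbon tetrabromide, BrC(Br)(Br)Br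
Why: Appel bromination of a primary allylic alcohol under neutral conditions; SN2′ attack is blocked by the fully substituted C5.

Step 4
Reactants: 5 pent-1-en-3-one
Product: 6 (Z)-3-(tert-butyldimethylsilyloxy)penta-1,3-diene
Conditions: TBSOTf, Et3N, Et2O, 0 °C
Reagents that add atoms: tert-butyldimethylsilyl trifluoromethanesulfonate, CC(C)(C)[Si](C)(C)OS(=O)(=O)C(F)(F)F
Why: Soft enolisation and O-silylation of an ethyl ketone gives the thermodynamically preferred Z silyl enol ether, in which the methyl group points away from the vinyl group so that the diene can reach the s-cis form.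

Step 5
Reactants: 6 (Z)-3-(tert-butyldimethylsilyloxy)penta-1,3-diene; 7 ethyl (E)-3-methyl-4-oxobut-2-enoate
Product: 8 ethyl (1S,2S,6S)-3-(tert-butyldimethylsilyloxy)-6-formyl-2,6-dimethylcyclohex-3-ene-1-carboxylate
Conditions: (R)-3,3-diphenyl-1-(2-methylphenyl)tetrahydro-1H,3H-pyrrolo[1,2-c][1,3,2]oxazaborole (15 mol %), HNTf2 (12 mol %), CH2Cl2, −78 °C
Reagents that add atoms: none
Why: Enantioselective Diels–Alder reaction of a 2-siloxydiene with a 2-methyl-3-alkoxycarbonyl enal under cationic oxazaborolidine catalysis: the boron-bound formyl group directs the nucleophilic diene terminus C11 to C10, and the E dienophile sets C2 and C9 trans and C15 and C9 cis, with the catalyst choosing the enal face. A formyl-endo approach is expected and puts C20 on the α face; the exo adduct would differ only at C11, and step 9 brings both to the same compound.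

Step 6
Reactants: 8 ethyl (1S,2S,6S)-3-(tert-butyldimethylsilyloxy)-6-formyl-2,6-dimethylcyclohex-3-ene-1-carboxylate
Product: 9 C2 allylic alcohol (2S)
Conditions: CH2=CHMgBr, THF, −78 °C; aq. NH4Cl at −78 °C
Reagents that add atoms: vinylmagnesium bromide, C=C[Mg]Br
Why: Grignard addition to the aldehyde, much faster than to the hindered ester. Felkin–Anh control by quaternary C1 (C10 large and anti to the nucleophile, which passes over the C15 methyl group) leads to the 2S carbinol.

Step 7
Reactants: 9 C2 allylic alcohol (2S)
Product: 10 C2 triethylsilyl ether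
Conditions: TESOTf, 2,6-lutidine, CH2Cl2, −78 °C
Reagents that add atoms: triethylsilyl trifluoromethanesulfonate, CC[Si](CC)(CC)OS(=O)(=O)C(F)(F)F
Why: Silylation of a neopentyl-type secondary alcohol with a silyl triflate; the TES ether withstands the carbanion chemistry ahead and can be removed later without touching acetates.

Step 8
Reactants: 10 C2 triethylsilyl ether
Product: 11 C12 enone with C20 on the α face
Conditions: Pd(OAc)2 (10 mol %), O2 (1 atm), DMSO, 45 °C
Reagents that add atoms: none
Why: Saegusa–Ito oxidation; divalent palladium binds C13 of the silyl enol ether and β-hydride elimination can only take a C14 hydrogen, so C13=C14 forms regiospecifically.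

Step 9
Reactants: 11 C12 enone with C20 on the α face
Product: 13 C12 enone with C20 on the β face, via lithium dienolate 12 (not isolated)
Conditions: LiN(i-Pr)2, THF, −78 °C; then AcOH in THF, −78 °C
Reagents that add atoms: none
Why: Kinetic protonation of an enolate: C1 is quaternary, so only C11–H can be removed. In the planar dienolate the C9 ester turns pseudoaxial to avoid the C11 methyl group and, together with C15, screens the β face, so the proton enters from the α face and pushes C20 to the β face.

Step 10
Reactants: 13 C12 enone with C20 on the β face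
Product: 15 bridged C9–O–C12 lactone, via hydroxy ester 14 (not isolated)
Conditions: NaBH4, CeCl3·7H2O, MeOH, −78 °C; work-up; DBU (cat.), toluene, 60 °C
Reagents that add atoms: none
Why: Luche 1,2-reduction followed by lactonisation: the pseudoaxial C9 ester blocks the β face, so hydride arrives from the α face and gives the 12β-alcohol. This alcohol is 1,3-diaxial to the ester and closes to the known 6-oxabicyclo[3.2.1]oct-3-en-7-one ring type.

Step 11
Reactants: 15 bridged C9–O–C12 lactone; 16 1,3-dithiane
Product: 18 C9 ketone bearing a 1,3-dithian-2-yl group, via 2-lithio-1,3-dithiane 17 (not isolated)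
Conditions: 16 (2.5 equiv), n-BuLi, THF, −30 °C; then 15, −78 → −20 °C; aq. NH4Cl
Reagents that add atoms: none
Why: Corey–Seebach acylation of a lithiated dithiane by a lactone: the tied-back carbonyl is accessible, ring opening frees the C12 alkoxide, and a second equivalent of 17 deprotonates the acidic C8–H of the product and so prevents double addition. Compound 18 may rest as its bridged lactol.

Step 12
Reactants: 18 C9 ketone bearing a 1,3-dithian-2-yl group; 4 (E)-4-bromo-3-chlorobut-2-en-2-yl trifluoromethanesulfonate
Product: 20 C8-alkylated keto dithiane, via sodium enolate 19 (not isolated)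
Conditions: NaH (1.0 equiv), THF/DMF, 0 °C; then 4, 0 °C → rt
Reagents that add atoms: none
Why: C-alkylation of a sulfur- and carbonyl-stabilised carbanion with a soft allylic bromide (SN2). In aprotic medium C8–H is far more acidic than the C12 hydroxyl, and the vinyl triflate never meets an alkyllithium.

Step 13
Reactants: 20 C8-alkylated keto dithiane
Product: 21 12α-acetate
Conditions: AcOH, PPh3, DIAD, toluene, 0 °C → rt
Reagents that add atoms: acetic acid, CC(=O)O
Why: Mitsunobu inversion: acetate displaces the activated 12β-oxygen from the open α face and installs the final acetate with the 12R configuration. SN2′ attack at C14 is hindered by quaternary C1, and C2 is still silylated.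

Step 14
Reactants: 21 12α-acetate
Product: 22 C2 alcohol
Conditions: HF·pyridine, pyridine, THF, 0 °C
Reagents that add atoms: none
Why: Fluoride-assisted cleavage of a TES ether under buffered acidic conditions, which leave acetate, dithiane and vinyl triflate untouched; basic fluoride sources are avoided because they eliminate vinyl triflates.

Step 15
Reactants: 22 C2 alcohol
Product: 23 2,12-diacetate C9 ketone
Conditions: Ac2O, DMAP, pyridine, CH2Cl2, rt
Reagents that add atoms: acetic anhydride, CC(=O)OC(C)=O
Why: DMAP-catalysed acetylation of the hindered allylic alcohol with retention at C2; no other hydroxyl group is present.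

Step 16
Reactants: 23 2,12-diacetate C9 ketone
Product: 24 C9 alcohol (9S)
Conditions: NaBH4, MeOH/THF, −20 → 0 °C
Reagents that add atoms: none
Why: Felkin–Anh reduction: C1 stands anti to the hydride and the bulky dithiane carbon C8 lies next to C10–H, which gives the 9S alcohol. The two sulfur atoms activate the ketone enough for NaBH4, which spares the acetates.

Step 17
Reactants: 24 C9 alcohol (9S)
Product: 25 C8 ketone with free C9 hydroxyl (acyloin)
Conditions: MeI, CaCO3, MeCN/H2O (9:1), 40 °C
Reagents that add atoms: water, O
Why: Alkylative dithiane hydrolysis (S-methylation, then hydrolysis of the sulfonium ion) under near-neutral conditions that do not enolise the acyloin or attack alkenes, acetates or triflate.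

Step 18
Reactants: 25 C8 ketone with free C9 hydroxyl (acyloin)
Product: 26 (7Z)-C7=C8 tert-butyldimethylsilyl enol ether with C9 OTBS
Conditions: TBSOTf (3 equiv), Et3N, CH2Cl2, −78 → 0 °C
Reagents that add atoms: tert-butyldimethylsilyl trifluoromethanesulfonate (two equivalents), CC(C)(C)[Si](C)(C)OS(=O)(=O)C(F)(F)F
Why: One-pot O-silylation of C9–OH and soft enolisation: the doubly activated allylic C7 protons are lost rather than the hindered C9–H. The conjugated enol ether forms with C6 trans to the bulky C9 branch, that is cis to OTBS (Z).

Step 19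
Reactants: 26 (7Z)-C7=C8 tert-butyldimethylsilyl enol ether with C9 OTBS; 27 2-chloropropanoyl chloride
Product: 29 3-siloxy-2-chloro-2-methylcyclobutanone (7S 8S; C17 epimers), via chloro(methyl)ketene 28 (not isolated)
Conditions: 27 (5 equiv, syringe pump), Et3N (6 equiv), hexane, reflux
Reagents that add atoms: none
Why: Et3N dehydrochlorinates 27 to ketene 28, whose carbonyl carbon C19 is attacked by the nucleophilic enol ether carbon C7, and the chlorinated carbon C17 then closes on the siloxy-stabilised C8 in a strongly asynchronous [2+2] cycloaddition that is suprafacial on the enol ether. The closest known reaction type is the cycloaddition of dichloro- and alkylchloroketenes with ketone silyl enol ethers to 3-siloxy-2-chlorocyclobutanones. The single ring formed, the cyclobutanone C7–C8–C17–C19, closes in this intermolecular [2+2] mode through the two new bonds C7–C19 and C8–C17. The relative configuration of C7 and C8 is fixed by the Z alkene: C6 and OTBS are cis on the double bond and stay cis on the ring, so C6 and C9 end trans as in the lactone of 34. The absolute sense is set by C9: in the reactive conformer C10 is anti to the incoming ketene, C9–H lies beside the C8 siloxy group (least A1,2 strain) and the C9 oxygen sits inside over C7–H, which exposes the face leading to the 7S,8S product. Regioselectivity follows from the polarity match of ketene and enol ether. A [4+2] path is closed because the tetrasubstituted C5=C6 unit cannot become s-cis without pressing OTf against C8, and the unactivated vinyl and C13=C14 alkenes are too poor as ketenophiles to compete. C17 forms as a mixture, which is harmless because step 21 erases it, and slow addition keeps the ketene concentration below the level at which dimerisation dominates.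

Step 20
Reactants: 29 3-siloxy-2-chloro-2-methylcyclobutanone (7S 8S; C17 epimers)
Product: 30 17-chloro γ-lactone
Conditions: mCPBA, CH2Cl2, 0 °C → rt
Reagents that add atoms: 3-chloroperbenzoic acid, OOC(=O)c1cccc(Cl)c1
Why: Baeyer–Villiger oxidation of a strained α-chlorocyclobutanone, which is far faster than epoxidation of the mono- and disubstituted or electron-poor alkenes present. The chlorine-bearing C17 migrates poorly, so C7 migrates with retention and oxygen enters between C19 and C7.

Step 21
Reactants: 30 17-chloro γ-lactone
Product: 31 seco lactone (17R)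
Conditions: Zn dust, AcOH/THF, 0 °C → rt; filtered crude, DBU (0.1 equiv), CH2Cl2, rt
Reagents that add atoms: none
Why: Reductive dehalogenation of an α-chloro ester; the zinc enolate is protonated at once by acetic acid, and vinyl chloride and vinyl triflate are inert to zinc. Catalytic DBU equilibrates C17 to the isomer with C18 trans to the bulky C9 branch and cis to OTBS, which is the 17R configuration of 34.

Step 22
Reactants: 31 seco lactone (17R)
Product: 33 ten-membered ring bis(silyl ether), via B-alkyl borane 32 (not isolated)
Conditions: 9-BBN-H, THF, rt; then slow addition to PdCl2(dppf) (20 mol %), AsPh3, Cs2CO3, DMF/THF/H2O, 50 °C, 1 mM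
Reagents that add atoms: none
Why: Anti-Markovnikov hydroboration of the only terminal alkene places boron on C4, 1,3 to the C2 acetate, so no β-elimination is possible. Intramolecular B-alkyl Suzuki–Miyaura coupling with the enol triflate then forms C4–C5 with retention of the alkene geometry, a reaction type established for macrocyclisation.

Step 23
Reactants: 33 ten-membered ring bis(silyl ether)
Product: 34 target CNP0296164.1
Conditions: HF·pyridine, THF, 0 → 40 °C
Reagents that add atoms: none
Why: Global fluoride-mediated desilylation under acidic buffering frees C8–OH and C9–OH without acetate migration, lactone opening or retro-aldol cleavage, all of which are base-promoted.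

## Compound list

1 | methyl 2-chloro-3-oxobutanoate | COC(=O)C(Cl)C(C)=O | starting material
2 | methyl (E)-2-chloro-3-(trifluoromethylsulfonyloxy)but-2-enoate (OTf cis to the ester, trans to Cl) | COC(=O)/C(Cl)=C(/C)OS(=O)(=O)C(F)(F)F | intermediate
3 | (E)-3-chloro-4-hydroxybut-2-en-2-yl trifluoromethanesulfonate | OC/C(Cl)=C(/C)OS(=O)(=O)C(F)(F)F | intermediate
4 | (E)-4-bromo-3-chlorobut-2-en-2-yl trifluoromethanesulfonate (C5–C7 fragment) | BrC/C(Cl)=C(/C)OS(=O)(=O)C(F)(F)F | intermediate
5 | pent-1-en-3-one | C=CC(=O)CC | starting material
6 | (Z)-3-(tert-butyldimethylsilyloxy)penta-1,3-diene | C=C/C(O[Si](C)(C)C(C)(C)C)=C/C | intermediate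
7 | ethyl (E)-3-methyl-4-oxobut-2-enoate | CCOC(=O)/C=C(\C)C=O | starting material
8 | ethyl (1S,2S,6S)-3-(tert-butyldimethylsilyloxy)-6-formyl-2,6-dimethylcyclohex-3-ene-1-carboxylate (ester and C15 β, formyl and C20 α) | CCOC(=O)[C@H]1[C@H](C)C(O[Si](C)(C)C(C)(C)C)=CC[C@]1(C)C=O | intermediate
9 | ethyl (1S,2S,6S)-3-(tert-butyldimethylsilyloxy)-6-[(1S)-1-hydroxyprop-2-enyl]-2,6-dimethylcyclohex-3-ene-1-carboxylate | CCOC(=O)[C@H]1[C@H](C)C(O[Si](C)(C)C(C)(C)C)=CC[C@]1(C)[C@@H](O)C=C | intermediate
10 | C2 triethylsilyl ether of 9 | CCOC(=O)[C@H]1[C@H](C)C(O[Si](C)(C)C(C)(C)C)=CC[C@]1(C)[C@@H](O[Si](CC)(CC)CC)C=C | intermediate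
11 | ethyl (1S,2S,6S)-2,6-dimethyl-3-oxo-6-[(1S)-1-(triethylsilyloxy)prop-2-enyl]cyclohex-4-ene-1-carboxylate (C20 α) | CCOC(=O)[C@H]1[C@H](C)C(=O)C=C[C@]1(C)[C@@H](O[Si](CC)(CC)CC)C=C | intermediate
12 | lithium C11=C12 dienolate of 11 | [Li+].CCOC(=O)[C@H]1C(C)=C([O-])C=C[C@]1(C)[C@@H](O[Si](CC)(CC)CC)C=C | intermediate
13 | ethyl (1S,2R,6S)-2,6-dimethyl-3-oxo-6-[(1S)-1-(triethylsilyloxy)prop-2-enyl]cyclohex-4-ene-1-carboxylate (C20 β) | CCOC(=O)[C@H]1[C@@H](C)C(=O)C=C[C@]1(C)[C@@H](O[Si](CC)(CC)CC)C=C | intermediate
14 | ethyl (1S,2R,3S,6S)-3-hydroxy-2,6-dimethyl-6-[(1S)-1-(triethylsilyloxy)prop-2-enyl]cyclohex-4-ene-1-carboxylate (12β-OH) | CCOC(=O)[C@H]1[C@@H](C)[C@@H](O)C=C[C@]1(C)[C@@H](O[Si](CC)(CC)CC)C=C | intermediate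
15 | 2,8-dimethyl-2-[(1S)-1-(triethylsilyloxy)prop-2-enyl]-6-oxabicyclo[3.2.1]oct-3-en-7-one (lactone bridge C9–O–C12 on the β face) | O=C1O[C@H]2C=C[C@](C)([C@@H](O[Si](CC)(CC)CC)C=C)[C@@H]1[C@H]2C | intermediate
16 | 1,3-dithiane | C1CSCSC1 | starting material
17 | 2-lithio-1,3-dithiane | [Li]C1SCCCS1 | intermediate
18 | 1,3-dithian-2-yl (1S,2R,3S,6S)-3-hydroxy-2,6-dimethyl-6-[(1S)-1-(triethylsilyloxy)prop-2-enyl]cyclohex-4-en-1-yl ketone | O=C(C1SCCCS1)[C@H]2[C@@H](C)[C@@H](O)C=C[C@]2(C)[C@@H](O[Si](CC)(CC)CC)C=C | intermediate
19 | sodium enolate of 18 (C8=C9) | [Na+].[O-]C(=C1SCCCS1)[C@H]2[C@@H](C)[C@@H](O)C=C[C@]2(C)[C@@H](O[Si](CC)(CC)CC)C=C | intermediate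
20 | C9 ketone, C8 dithiane carrying the (E)-2-chloro-3-(triflyloxy)but-2-enyl chain, 12β-OH, 2-OTES | FC(F)(F)S(=O)(=O)O/C(C)=C(/Cl)CC1(SCCCS1)C(=O)[C@H]2[C@@H](C)[C@@H](O)C=C[C@]2(C)[C@@H](O[Si](CC)(CC)CC)C=C | intermediate
21 | as 20, with 12α-OAc in place of 12β-OH | FC(F)(F)S(=O)(=O)O/C(C)=C(/Cl)CC1(SCCCS1)C(=O)[C@H]2[C@@H](C)[C@H](OC(C)=O)C=C[C@]2(C)[C@@H](O[Si](CC)(CC)CC)C=C | intermediate
22 | as 21, with free (2S)-OH | FC(F)(F)S(=O)(=O)O/C(C)=C(/Cl)CC1(SCCCS1)C(=O)[C@H]2[C@@H](C)[C@H](OC(C)=O)C=C[C@]2(C)[C@@H](O)C=C | intermediate
23 | 2,12-diacetate, C9 ketone, C8 dithiane | FC(F)(F)S(=O)(=O)O/C(C)=C(/Cl)CC1(SCCCS1)C(=O)[C@H]2[C@@H](C)[C@H](OC(C)=O)C=C[C@]2(C)[C@@H](OC(C)=O)C=C | intermediate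
24 | 2,12-diacetate, (9S)-alcohol, C8 dithiane | FC(F)(F)S(=O)(=O)O/C(C)=C(/Cl)CC1(SCCCS1)[C@@H](O)[C@H]2[C@@H](C)[C@H](OC(C)=O)C=C[C@]2(C)[C@@H](OC(C)=O)C=C | intermediate
25 | 2,12-diacetate, C8 ketone, (9S)-hydroxyl (acyloin) | FC(F)(F)S(=O)(=O)O/C(C)=C(/Cl)CC(=O)[C@@H](O)[C@H]2[C@@H](C)[C@H](OC(C)=O)C=C[C@]2(C)[C@@H](OC(C)=O)C=C | intermediate
26 | (7Z)-C7=C8 TBS enol ether (C6 cis to OTBS), (9S)-OTBS, C5 enol triflate, C6 chloride, 2,12-diacetate, C3=C4 vinyl | FC(F)(F)S(=O)(=O)O/C(C)=C(/Cl)\C=C(/O[Si](C)(C)C(C)(C)C)[C@@H](O[Si](C)(C)C(C)(C)C)[C@H]2[C@@H](C)[C@H](OC(C)=O)C=C[C@]2(C)[C@@H](OC(C)=O)C=C | intermediate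
27 | 2-chloropropanoyl chloride | CC(Cl)C(Cl)=O | starting material
28 | chloro(methyl)ketene | CC(Cl)=C=O | intermediate
29 | cyclobutanone C7–C8–C17–C19 (7S,8S; C6 and OTBS on one ring face, H7 and C9 on the other; C17 Cl/Me as epimers) | FC(F)(F)S(=O)(=O)O/C(C)=C(/Cl)[C@@H]1C(=O)C(C)(Cl)[C@@]1(O[Si](C)(C)C(C)(C)C)[C@@H](O[Si](C)(C)C(C)(C)C)[C@H]2[C@@H](C)[C@H](OC(C)=O)C=C[C@]2(C)[C@@H](OC(C)=O)C=C | intermediate
30 | 17-chloro-17-methyl γ-lactone (O between C19 and C7, C7 retained; C17 epimers) | FC(F)(F)S(=O)(=O)O/C(C)=C(/Cl)[C@@H]1OC(=O)C(C)(Cl)[C@@]1(O[Si](C)(C)C(C)(C)C)[C@@H](O[Si](C)(C)C(C)(C)C)[C@H]2[C@@H](C)[C@H](OC(C)=O)C=C[C@]2(C)[C@@H](OC(C)=O)C=C | intermediate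
31 | seco lactone, (17R)-methyl cis to 8-OTBS | FC(F)(F)S(=O)(=O)O/C(C)=C(/Cl)[C@@H]1OC(=O)[C@H](C)[C@@]1(O[Si](C)(C)C(C)(C)C)[C@@H](O[Si](C)(C)C(C)(C)C)[C@H]2[C@@H](C)[C@H](OC(C)=O)C=C[C@]2(C)[C@@H](OC(C)=O)C=C | intermediate
32 | C4 9-borabicyclo[3.3.1]nonan-9-yl derivative of 31 | FC(F)(F)S(=O)(=O)O/C(C)=C(/Cl)[C@@H]1OC(=O)[C@H](C)[C@@]1(O[Si](C)(C)C(C)(C)C)[C@@H](O[Si](C)(C)C(C)(C)C)[C@H]2[C@@H](C)[C@H](OC(C)=O)C=C[C@]2(C)[C@@H](OC(C)=O)CCB3C4CCCC3CCC4 | intermediate
33 | 8,9-bis(tert-butyldimethylsilyl) ether of 34 | CC(=O)O[C@H]1CC/C(C)=C(/Cl)[C@@H]2OC(=O)[C@H](C)[C@@]2(O[Si](C)(C)C(C)(C)C)[C@@H](O[Si](C)(C)C(C)(C)C)[C@H]2[C@@H](C)[C@H](OC(C)=O)C=C[C@@]21C | intermediate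
34 | CNP0296164.1, (1S,2S,5E,7R,8R,9S,10S,11R,12R,17R)-2,12-diacetoxy-6-chloro-8,9-dihydroxybriara-5,13-dien-19,7-olide | CC(=O)O[C@H]1CC/C(C)=C(/Cl)[C@@H]2OC(=O)[C@H](C)[C@@]2(O)[C@@H](O)[C@H]2[C@@H](C)[C@H](OC(C)=O)C=C[C@@]21C | target

## Step count and least certain steps

Total step count: 23. Longest linear sequence: 20 steps (steps 4–23, from 5). Steps 1–3 form the side branch that delivers 4.

**Step 19 (key step).**
- *Main danger:* C8–C17 must form between two fully substituted carbons. The zwitterion formed after C7–C19 bonding may therefore collapse by silyl transfer or proton loss to open-chain C7 acylation instead of closing.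
- *Reactivity:* the enol ether is also deactivated by its electron-poor alkenyl substituent, so ketene oligomerisation may outrun addition.
- *Face selectivity:* it rests on a conformational preference at C9 that is not enforced by strong allylic strain.
- *Fallback:*
  1. From 26, dichloroketene (Cl3CCOCl, Zn–Cu couple, Et2O), the most electrophilic ketene and the least demanding at the closing carbon, would give the 17,17-dichlorocyclobutanone F1.
  2. Peracid oxidation as in step 20 gives the dichlorolactone F2.
  3. Zinc in acetic acid gives the C17-unsubstituted lactone F3.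
  4. LiN(SiMe3)2 and MeI at −78 °C bring in C18 anti to the C9 branch. This returns the route to 31.

**Step 22.**
- *What may go wrong:* the strained ten-membered transition state slows transmetallation and reductive elimination. Intermolecular coupling, protodeboronation, hydrolysis of the triflate, or ionisation of the C12 allylic acetate by zerovalent palladium may then take over.
- *Fallback:*
  1. From 31, Stille coupling with tributyl(vinyl)stannane (Pd(PPh3)4, LiCl, THF) replaces the triflate and gives the C5 vinyl compound F4, whose inner vinyl carbon becomes C4.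
  2. Ring-closing metathesis with the second-generation Grubbs catalyst joins C3 to C4 with loss of ethene and gives the ten-membered 3,5-diene F5.
  3. Diimide (potassium azodicarboxylate, AcOH) saturates the strained disubstituted C3=C4 bond in preference to the hindered C13=C14 and the tetrasubstituted C5=C6 bonds. This returns the route to 33.

**Step 21.**
- *What may go wrong:* the zinc enolate has the C8 siloxy group in the β-position, and loss of silanolate to a butenolide may compete with protonation. The DBU equilibration carries the same E1cB risk.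
- *Fallback:* the mechanism is changed from a two-electron enolate route to a radical chain, which has no anionic intermediate. From 30, Bu3SnH with Et3B and air in toluene at rt abstracts the tertiary chlorine, and the C17 radical takes hydrogen. Vinyl chloride and vinyl triflate are inert under these conditions. The route continues at 31 without any new compound.

**Step 13.**
- *What may go wrong:* the 12β-hydroxyl is axial, flanked by C11, and may be tied up as a lactol with the C9 ketone. Slow activation, elimination to a cyclohexadiene, or allylic transposition are the likely failures.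
- *Fallback:*
  1. Activation is separated from displacement. From 20, ClCH2SO2Cl and pyridine give the C12 chloromethanesulfonate F6.
  2. CsOAc with 18-crown-6 in toluene displaces it.
  3. Even if ionisation intervenes, acetate should still enter at C12 from the open α face, so the route returns to 21.

**Step 5.**
- *What may go wrong:* the strongly acidic catalyst may strip the silyl dienol ether or divert it to a Mukaiyama–Michael path. Enantioface selection is untested for this diene and dienophile pair.
- *Fallback:*
  1. From 6 and 7, Me2AlCl in CH2Cl2 gives racemic 8, and step 6 gives racemic 9.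
  2. Dess–Martin oxidation gives the racemic vinyl ketone F7.
  3. Corey–Bakshi–Shibata reduction with the (R)-B-methyl oxazaborolidine and catecholborane fixes C2 as S in both antipodes, the quaternary C1 acting as the large group.
  4. The antipodes thereby become diastereomers: 9 and the 2S alcohol on the enantiomeric ring F8. These are separated by chromatography, and the route is rejoined at 9.

## Further compounds

F1 | step 19 | 17,17-dichlorocyclobutanone from 26 and dichloroketene | FC(F)(F)S(=O)(=O)O/C(C)=C(/Cl)[C@@H]1C(=O)C(Cl)(Cl)[C@@]1(O[Si](C)(C)C(C)(C)C)[C@@H](O[Si](C)(C)C(C)(C)C)[C@H]2[C@@H](C)[C@H](OC(C)=O)C=C[C@]2(C)[C@@H](OC(C)=O)C=C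
F2 | step 19 | 17,17-dichloro γ-lactone | FC(F)(F)S(=O)(=O)O/C(C)=C(/Cl)[C@@H]1OC(=O)C(Cl)(Cl)[C@@]1(O[Si](C)(C)C(C)(C)C)[C@@H](O[Si](C)(C)C(C)(C)C)[C@H]2[C@@H](C)[C@H](OC(C)=O)C=C[C@]2(C)[C@@H](OC(C)=O)C=C
F3 | step 19 | C17-unsubstituted γ-lactone | FC(F)(F)S(=O)(=O)O/C(C)=C(/Cl)[C@@H]1OC(=O)C[C@@]1(O[Si](C)(C)C(C)(C)C)[C@@H](O[Si](C)(C)C(C)(C)C)[C@H]2[C@@H](C)[C@H](OC(C)=O)C=C[C@]2(C)[C@@H](OC(C)=O)C=C
F4 | step 22 | C5 vinyl analogue of 31 | C=C/C(C)=C(/Cl)[C@@H]1OC(=O)[C@H](C)[C@@]1(O[Si](C)(C)C(C)(C)C)[C@@H](O[Si](C)(C)C(C)(C)C)[C@H]2[C@@H](C)[C@H](OC(C)=O)C=C[C@]2(C)[C@@H](OC(C)=O)C=C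
F5 | step 22 | ten-membered (3Z)-3,5-diene, 3,4-didehydro-33 | CC(=O)O[C@H]1/C=C\C(C)=C(\Cl)[C@@H]2OC(=O)[C@H](C)[C@@]2(O[Si](C)(C)C(C)(C)C)[C@@H](O[Si](C)(C)C(C)(C)C)[C@H]2[C@@H](C)[C@H](OC(C)=O)C=C[C@@]21C
F0 | step 21 | none | none
F6 | step 13 | 12β-chloromethanesulfonate of 20 | FC(F)(F)S(=O)(=O)O/C(C)=C(/Cl)CC1(SCCCS1)C(=O)[C@H]2[C@@H](C)[C@@H](OS(=O)(=O)CCl)C=C[C@]2(C)[C@@H](O[Si](CC)(CC)CC)C=C
F7 | step 5 | C2 vinyl ketone (racemic; the antipode leading to 9 is drawn) | CCOC(=O)[C@H]1[C@H](C)C(O[Si](C)(C)C(C)(C)C)=CC[C@]1(C)C(=O)C=C
F8 | step 5 | (2S)-alcohol on the enantiomeric ring, diastereomer of 9 | CCOC(=O)[C@@H]1[C@@H](C)C(O[Si](C)(C)C(C)(C)C)=CC[C@@]1(C)[C@@H](O)C=C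
A1 | alternative 1 | ten-membered 5,6-allene hydroxy acid, 9-OTES, 2,12-diacetate (allene axis as needed for anti addition) | CC(=O)O[C@H]1CCC(C)=C=C[C@@](O)([C@@H](C)C(O)=O)[C@@H](O[Si](CC)(CC)CC)[C@H]2[C@@H](C)[C@H](OC(C)=O)C=C[C@@]21C
A2 | alternative 1 | C9 triethylsilyl ether of 34 | CC(=O)O[C@H]1CC/C(C)=C(/Cl)[C@@H]2OC(=O)[C@H](C)[C@@]2(O)[C@@H](O[Si](CC)(CC)CC)[C@H]2[C@@H](C)[C@H](OC(C)=O)C=C[C@@]21C
A3 | alternative 2 | tricyclic chlorocyclohexadiene with intact C3–C8 bond, trans-fused at C3/C8 | CC(=O)O[C@H]1[C@@H]2C=C(C)C(Cl)=C[C@@]2([C@@H](C)C(=O)OC(C)(C)C)[C@@H](O[Si](C)(C)C(C)(C)C)[C@H]3[C@@H](C)[C@H](OC(C)=O)C=C[C@@]31C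
A4 | alternative 2 | ten-membered triene, C3=C4 E, C5=C6 ring-cis, C7=C8 E | CC(=O)O[C@H]1/C=C/C(C)=C(Cl)\C=C(/[C@@H](C)C(=O)OC(C)(C)C)[C@@H](O[Si](C)(C)C(C)(C)C)[C@H]2[C@@H](C)[C@H](OC(C)=O)C=C[C@@]21C
A5 | alternative 3 | C9 δ-lactone closed on C13–O, with (Z)-3-benzyloxy-2-methylprop-1-enyl at C13, 12-OTBS, 11-methyl | O=C1C[C@@H](C)[C@H](O[Si](C)(C)C(C)(C)C)[C@H](/C=C(\COCc2ccccc2)C)O1
A6 | alternative 3 | cyclohexene C9 carboxylic acid with quaternary C1 (C2 as benzyloxymethyl) | OC(=O)[C@H]1[C@@H](C)[C@H](O[Si](C)(C)C(C)(C)C)C=C[C@]1(C)COCc2ccccc2
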